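**Retrosynthetic overview**

1. The target is 3β,19-diacetoxy-6β-hydroxy-9α,13R:15,16-diepoxylabd-14-en-7-one. Late disconnections: 6β-OH (inverting acyl shift of a C6–C7 enol ester epoxide), C14=C15 (dehydration of a 14-ol), C9–O (oxa-Michael addition of the C13 hydroxyl to a Δ8-en-7-one) and C9–C11 (acetylide addition to a vinylogous ester).
2. Ring B is opened at C8–C9 (Claisen condensation) and C7–C8 (Grignard opening of a temporary δ-lactone C19–O–C7), which leaves ring A carrying the lactone and a C9 ester.
3. Ring A (key step) is opened at C2–C3 and C5–C10: a formal [3+3] annulation of the extended enolate of methyl tiglate with a formyl lactone. The enabling feature is that quaternary C4 holds two electrophilic carbons in a 1,3-relationship, C3 (formyl) and C5 (β-carbon of the C5=C6–C7(=O)–O–C19 lactone ring), while the tiglate unit C2–C1=C10(C20)–C9 is nucleophilic first at C2 (γ) and then at C10 (α).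
4. Stereochemistry: C4 comes from a Sharpless epoxidation (transferred by a 1,2-shift); C5 and C10 are relayed from C4 in the key step through the lactone tether; C3, C8, C9 and C6 follow by substrate control; C13 comes from (3R,4R)-tetrahydrofuran-3,4-diol.
5. Order of ring formation: temporary δ-lactone, ring A, ring B (lactone opened), tetrahydrofuran ring of the spiro ether (its oxolane partner arrives with the side-chain fragment), then the dihydrofuran double bond.

Key step: step 9

Remark: labdane numbering (C1–C20) and the α/β convention of the usual labdane drawing are used for all intermediates, and (3R,4R)-tetrahydrofuran-3,4-diol (1,4-anhydro-D-threitol) is assumed to be purchasable.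

**Route**

Step 1
Reactants: 1 geraniol
Product: 2 (2S,3S)-2,3-epoxygeraniol
Conditions: Ti(OiPr)4 (5 mol %), L-(+)-diethyl tartrate (6 mol %), t-BuOOH, 4 Å molecular sieves, CH2Cl2, −20 °C
Reagents that add atoms: tert-butyl hydroperoxide, CC(C)(C)OO
Why: Sharpless asymmetric epoxidation of the allylic alcohol, in which the L-(+)-tartrate–titanium complex should deliver oxygen to the alkene face that gives the (2S,3S)-epoxide; this catalyst-set stereochemistry is the source of C4 of the target.

Step 2
Reactants: 2 (2S,3S)-2,3-epoxygeraniol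
Product: 3 tert-butyldimethylsilyl ether of 2
Conditions: t-BuMe2SiCl, imidazole, DMF, 0 °C → rt
Reagents that add atoms: tert-butyldimethylsilyl chloride, CC(C)(C)[Si](C)(C)Cl
Why: Standard silylation of the primary alcohol, which creates the siloxymethyl group that migrates in step 3.

Step 3
Reactants: 3 tert-butyldimethylsilyl ether of 2
Product: 4 (S)-2-[(tert-butyldimethylsilyloxy)methyl]-2,6-dimethylhept-5-enal
Conditions: MeAl(OAr)2 (Ar = 4-bromo-2,6-di-tert-butylphenyl; 20 mol %), CH2Cl2, −78 → −20 °C
Reagents that add atoms: none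
Why: Lewis-acid-promoted semipinacol-type rearrangement of a 2,3-epoxy silyl ether, in which ionisation of the tertiary C–O bond and anti 1,2-shift of the siloxymethyl group should give the α-quaternary aldehyde with inversion, so that the epoxide configuration becomes that of the quaternary carbon (C4 of the target).

Step 4
Reactants: 4 (S)-2-[(tert-butyldimethylsilyloxy)methyl]-2,6-dimethylhept-5-enal
Product: 5 dimethyl acetal of 4
Conditions: MeOSiMe3, Me3SiOTf (2 mol %), CH2Cl2, −78 °C
Reagents that add atoms: methoxytrimethylsilane, CO[Si](C)(C)C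
Why: Aprotic acetalisation under silyl triflate catalysis masks the hindered aldehyde (the future C3) without touching the silyl ether, the alkene or the stereocentre.

Step 5
Reactants: 5 dimethyl acetal of 4
Product: 7 (S)-5-(tert-butyldimethylsilyloxy)-4-(dimethoxymethyl)-4-methylpentanoic acid, via aldehyde 6 (not isolated)
Conditions: O3, CH2Cl2, −78 °C; PPh3; then NaClO2, NaH2PO4, 2-methyl-2-butene, t-BuOH/H2O, 0 °C → rt
Reagents that add atoms: ozone, [O-][O+]=O; sodium chlorite, [Na+].[O-]Cl=O
Why: Ozonolysis of the trisubstituted alkene followed by Pinnick oxidation should give the acid that holds C5, C6 and C7, with silyl ether and acetal surviving both buffered stages.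

Step 6
Reactants: 7 (S)-5-(tert-butyldimethylsilyloxy)-4-(dimethoxymethyl)-4-methylpentanoic acid
Product: 9 (S)-5-(dimethoxymethyl)-5-methyltetrahydro-2H-pyran-2-one, via hydroxy acid 8 (not isolated)
Conditions: camphorsulfonic acid (10 mol %), MeOH, rt; then PhMe, 80 °C
Reagents that add atoms: none
Why: Acid-catalysed methanolysis of the primary silyl ether and lactonisation of the δ-hydroxy acid (helped by the quaternary centre) should build the temporary δ-lactone ring C19–O–C7(=O), the dimethyl acetal being stable in methanol.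

Step 7
Reactants: 9 (S)-5-(dimethoxymethyl)-5-methyltetrahydro-2H-pyran-2-one
Product: 11 (S)-5-(dimethoxymethyl)-5-methyl-5,6-dihydro-2H-pyran-2-one, via selenide 10 (not isolated)
Conditions: LiN(iPr)2, THF, −78 °C; PhSeBr; then H2O2, pyridine, CH2Cl2, 0 °C → rt
Reagents that add atoms: none
Why: α-Selenenylation of the lactone enolate and selenoxide syn-elimination introduce the C5=C6 double bond, the only direction open because C4 is quaternary.

Step 8
Reactants: 11 (S)-5-(dimethoxymethyl)-5-methyl-5,6-dihydro-2H-pyran-2-one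
Product: 12 (S)-3-methyl-6-oxo-3,6-dihydro-2H-pyran-3-carbaldehyde
Conditions: 2 M HCl, THF, rt
Reagents that add atoms: water, O
Why: Acid hydrolysis of the acetal releases the non-enolisable aldehyde; the two oxidised arms on C4 stay different (aldehyde and lactone), so no degenerate translactonisation can racemise the quaternary centre.

Step 9
Reactants: 12 (S)-3-methyl-6-oxo-3,6-dihydro-2H-pyran-3-carbaldehyde; 13 methyl tiglate
Product: 15 bicyclic lactone ester methyl 8-hydroxy-5,8a-dimethyl-3-oxo-3,4,4a,5,8,8a-hexahydro-1H-isochromene-5-carboxylate, via hydroxy enoate 14 (not isolated)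
Conditions: LiN(iPr)2 (2.6 equiv), 13 (2.6 equiv), THF/DMPU (4:1), −78 °C; then 12, −78 → −30 °C; AcOH, −78 °C
Reagents that add atoms: none
Why: Proposed new method: the lithium dienolate of 13 should add through its γ-carbon (C2) to the non-enolisable formyl group of 12 to give alkoxide 14, a second γ-deprotonation of this (E)-enoate by the excess dienolate should give the (Z)-configured dienolate dianion, and its α-carbon (C10) should then add to C5 of the unsaturated δ-lactone; the closest known reaction types are the thermodynamically controlled vinylogous aldol addition and the deconjugative α-Michael addition of ester dienolates, and the amine-mediated formal [3+3] annulation of enals in which a dienamine reacts first at its γ- and then at its α-carbon. Only ring A is closed, by a 6-exo-trig Michael addition of the enolate carbon C10 onto C5, after the intermolecular C2–C3 bond has tied the two partners together. C5 is controlled by the tether and the temporary lactone ring: C10 can only reach the face of C5 that carries the C3 arm of quaternary C4, so ring A becomes cis-fused to the lactone and H-5 ends cis to the C18 methyl group and anti to C19, as in the target. C10 is controlled by the dienolate geometry: in the extended (s-trans) dienolate the C20 methyl group is the inside substituent and becomes pseudo-axial and syn to C19, while the enolate carbon C9 stays outside and ends trans to C6, which is the relationship needed for the trans-decalin. C3 is formed without reliable control and both epimers are converged in steps 10 and 11. The step needs γ- over α-selectivity in the aldol stage and attack at the aldehyde instead of the lactone carbonyl, which the quaternary C4 next to the formyl group (the α-adduct would join two fully substituted carbons and reverts), the low temperature and the intramolecular nature of the Michael stage should secure.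

Step 10
Reactants: 15 bicyclic lactone ester (C3 epimers)
Product: 16 enone methyl 5,8a-dimethyl-3,8-dioxo-3,4,4a,5,8,8a-hexahydro-1H-isochromene-5-carboxylate
Conditions: Dess–Martin periodinane, NaHCO3, CH2Cl2, rt
Reagents that add atoms: none
Why: Dess–Martin oxidation of the allylic alcohol converges both C3 epimers to one enone.

Step 11
Reactants: 16 enone
Product: 18 3β-alcohol methyl 8-hydroxy-5,8a-dimethyl-3-oxooctahydro-1H-isochromene-5-carboxylate, via saturated ketone 17 (not isolated)
Conditions: H2 (1 atm), Pd/C, EtOAc, rt; filtration; then NaBH4, MeOH, −20 °C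
Reagents that add atoms: none
Why: Hydrogenation of the enone C1=C2 bond and borohydride reduction of the 3-ketone, where axial hydride delivery from the α-face (the β-face is blocked by the axial C19 methylene and C20 methyl groups) should give the equatorial 3β-alcohol.

Step 12
Reactants: 18 3β-alcohol
Product: 19 hydroxy ketone methyl 4-hydroxy-3-(hydroxymethyl)-1,3-dimethyl-2-(2-oxobutyl)cyclohexane-1-carboxylate
Conditions: EtMgBr (3 equiv), THF, −78 → −40 °C; aq. NH4Cl
Reagents that add atoms: ethylmagnesium bromide, CC[Mg]Br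
Why: Mono-addition of a Grignard reagent to the δ-lactone at low temperature (stable magnesium hemiketalate) should give the ethyl ketone carrying C8 and C17 and free the 19-hydroxyl group, while the neopentyl ester on quaternary C10 should not compete.

Step 13
Reactants: 19 hydroxy ketone
Product: 20 dione 3β,19-dihydroxy-11,12,13,14,15,16-hexanorlabdane-7,9-dione
Conditions: KOt-Bu (4 equiv), THF, 0 °C → rt; then 1 M HCl to pH 3
Reagents that add atoms: none
Why: Intramolecular Claisen condensation in which the C8 enolate of the ethyl ketone acylates the C9 ester (6-exo-trig closure of ring B), driven by formation of the 1,3-diketonate; the trans ring fusion is already fixed by C5 and C10.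

Step 14
Reactants: 20 dione
Product: 21 vinylogous ester 7-isobutoxy-3β,19-dihydroxy-11,12,13,14,15,16-hexanorlabd-7-en-9-one
Conditions: i-BuOH, TsOH (5 mol %), PhH, reflux, Dean–Stark trap
Reagents that add atoms: 2-methylpropan-1-ol, CC(C)CO
Why: Acid-catalysed enol etherification of the unsymmetrical 1,3-dione under thermodynamic control should place the alkoxy group on the less hindered C7 and keep the neopentyl C9 carbonyl as the ketone, as needed for a Stork–Danheiser sequence.

Step 15
Reactants: 21 vinylogous ester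
Product: 22 3β,19-O-isopropylidene acetal of 21
Conditions: 2-methoxypropene, pyridinium p-toluenesulfonate (5 mol %), CH2Cl2, 0 °C
Reagents that add atoms: 2-methoxypropene, COC(C)=C
Why: Acetonide formation on the 3β,19-diol (cis-fused 1,3-dioxane) under mild acid that the enol ether survives removes both hydroxyl protons before the organometallic step.

Step 16
Reactants: 23 (3R,4R)-tetrahydrofuran-3,4-diol
Product: 24 (3R,4R)-4-(triisopropylsilyloxy)tetrahydrofuran-3-ol
Conditions: NaH (1.0 equiv), THF, 0 °C; then i-Pr3SiCl (1.0 equiv), rt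
Reagents that add atoms: triisopropylsilyl chloride, CC(C)[Si](Cl)(C(C)C)C(C)C
Why: Monosilylation of the C2-symmetric trans-diol through its mono-alkoxide; the two hydroxyl groups are equivalent, and the bulky silyl group does not migrate in later basic steps.

Step 17
Reactants: 24 (3R,4R)-4-(triisopropylsilyloxy)tetrahydrofuran-3-ol
Product: 25 (R)-4-(triisopropylsilyloxy)dihydrofuran-3(2H)-one
Conditions: Dess–Martin periodinane, NaHCO3, CH2Cl2, 0 °C → rt
Reagents that add atoms: none
Why: Buffered Dess–Martin oxidation gives the α-silyloxy ketone without epimerising the stereocentre next to the carbonyl group.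

Step 18
Reactants: 25 (R)-4-(triisopropylsilyloxy)dihydrofuran-3(2H)-one
Product: 26 (3S,4R)-3-ethynyl-4-(triisopropylsilyloxy)tetrahydrofuran-3-ol
Conditions: HC≡CMgBr, THF, −78 °C; aq. NH4Cl
Reagents that add atoms: ethynylmagnesium bromide, C#C[Mg]Br
Why: Grignard addition to the cyclic α-silyloxy ketone, in which the acetylide should attack the carbonyl face anti to the bulky silyloxy group; this sets the tertiary carbinol carbon (C13 of the target) from the tartrate-derived centre.

Step 19
Reactants: 22 3β,19-O-isopropylidene vinylogous ester; 26 (3S,4R)-3-ethynyl-4-(triisopropylsilyloxy)tetrahydrofuran-3-ol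
Product: 27 adduct 7-isobutoxy-9ξ,13-dihydroxy-3β,19-(isopropylidenedioxy)-14-(triisopropylsilyloxy)-15,16-epoxylabd-7-en-11-yne
Conditions: 26 (1.5 equiv), n-BuLi (3.0 equiv), THF, −78 °C; CeCl3, −78 °C; then 22, −78 → −20 °C; aq. NaHCO3
Reagents that add atoms: none
Why: Stork–Danheiser-type 1,2-addition of a small, weakly basic cerium acetylide to the hindered C9 carbonyl of the vinylogous ester forms the C9–C11 bond; the C9 configuration is irrelevant because this centre is ionised in step 21.

Step 20
Reactants: 27 adduct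
Product: 28 7-isobutoxy-9ξ,13-dihydroxy-3β,19-(isopropylidenedioxy)-14-(triisopropylsilyloxy)-15,16-epoxylabd-7-ene
Conditions: H2 (1 atm), Pd/C, EtOAc, Et3N (1 vol %), rt
Reagents that add atoms: none
Why: Heterogeneous hydrogenation saturates the alkyne to the C11–C12 bridge, while the tetrasubstituted enol ether should resist reduction and triethylamine keeps the acid-labile carbinol intact.

Step 21
Reactants: 28 hydrogenated adduct
Product: 30 spiro ether diol 3β,19-dihydroxy-14-(triisopropylsilyloxy)-9α,13:15,16-diepoxylabdan-7-one, via enone 29 (not isolated)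
Conditions: 1 M HCl, THF, rt; aq. NaHCO3; then KOt-Bu (0.3 equiv), THF, −20 → 0 °C
Reagents that add atoms: water, O
Why: Acid hydrolysis of the enol ether with loss of the tertiary C9 hydroxyl gives the transposed Δ8-en-7-one (Stork–Danheiser) and cleaves the acetonide; base-catalysed 5-exo-trig oxa-Michael addition of the C13 hydroxyl should then attack C9 from the α-face, anti to the axial C20 methyl group, while C8 equilibrates to the equatorial α-methyl epimer.

Step 22
Reactants: 30 spiro ether diol
Product: 31 3β,19-diacetoxy-14-(triisopropylsilyloxy)-9α,13:15,16-diepoxylabdan-7-one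
Conditions: Ac2O, pyridine, 4-dimethylaminopyridine (5 mol %), CH2Cl2, 0 °C → rt
Reagents that add atoms: acetic anhydride, CC(=O)OC(C)=O
Why: Standard acetylation of the equatorial 3β- and the primary 19-hydroxyl groups, the only free hydroxyl groups present.

Step 23
Reactants: 31 diacetate
Product: 32 enol ester 3β,19-diacetoxy-7-(chloroacetoxy)-14-(triisopropylsilyloxy)-9α,13:15,16-diepoxylabd-6-ene
Conditions: KN(SiMe3)2 (1.1 equiv), THF, −78 °C; then (ClCH2CO)2O, −78 °C
Reagents that add atoms: chloroacetic anhydride, ClCC(=O)OC(=O)CCl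
Why: Kinetic deprotonation of the ketone on its less substituted side (C6) by a hindered amide base and O-acylation of the potassium enolate give the enol ester; the acetates are much weaker carbon acids and should not be deprotonated at −78 °C.

Step 24
Reactants: 32 enol ester
Product: 34 3β,19-diacetoxy-6β-(chloroacetoxy)-14-(triisopropylsilyloxy)-9α,13:15,16-diepoxylabdan-7-one, via epoxide 33 (not isolated)
Conditions: dimethyldioxirane (acetone solution), CH2Cl2, −20 → 0 °C; evaporation; then PhMe, 150 °C, sealed tube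
Reagents that add atoms: dimethyldioxirane, CC1(C)OO1
Why: Epoxidation of the enol ester from the less hindered α-face (the β-face is shielded by the axial C19 and C20 groups) and thermal, acid-free enol ester epoxide rearrangement, in which the acyl carbonyl oxygen should open the epoxide at C6 intramolecularly with inversion; this places the acyloxy group in the axial 6β position and makes C7 the ketone.

Step 25
Reactants: 34 6β-chloroacetoxy ketone
Product: 35 3β,19-diacetoxy-6β-(chloroacetoxy)-14-hydroxy-9α,13:15,16-diepoxylabdan-7-one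
Conditions: HF·pyridine, pyridine, THF, 0 °C → rt
Reagents that add atoms: none
Why: Fluoride-mediated cleavage of the triisopropylsilyl ether, to which the esters and the α-acyloxy ketone are stable under buffered conditions.

Step 26
Reactants: 35 14-alcohol
Product: 36 3β,19-diacetoxy-6β-(chloroacetoxy)-9α,13R:15,16-diepoxylabd-14-en-7-one
Conditions: Burgess reagent, PhH, 50 °C
Reagents that add atoms: none
Why: Burgess dehydration (syn-elimination through the sulfamate ester) of the secondary alcohol can only take a hydrogen from C15 because C13 is quaternary, which gives the C14=C15 enol ether under neutral conditions that should not aromatise the 2,3-dihydrofuran.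

Step 27
Reactants: 36 enol ether chloroacetate
Product: 37 CNP0317137.1, 3β,19-diacetoxy-6β-hydroxy-9α,13R:15,16-diepoxylabd-14-en-7-one
Conditions: thiourea, NaHCO3, EtOH/THF, 50 °C
Reagents that add atoms: none
Why: Selective removal of the chloroacetate by thiourea (S-alkylation, then cyclisation onto the ester carbonyl) under nearly neutral conditions should leave the two acetates, the α-ketol and the acid-labile enol ether untouched.

**Compound list**

1 | geraniol, (E)-3,7-dimethylocta-2,6-dien-1-ol | CC(C)=CCC/C(C)=C/CO | starting material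
2 | (2S,3S)-2,3-epoxygeraniol | CC(C)=CCC[C@]1(C)O[C@H]1CO | intermediate
3 | tert-butyldimethylsilyl ether of (2S,3S)-2,3-epoxygeraniol | CC(C)=CCC[C@]1(C)O[C@H]1CO[Si](C)(C)C(C)(C)C | intermediate
4 | (S)-2-[(tert-butyldimethylsilyloxy)methyl]-2,6-dimethylhept-5-enal | CC(C)(C)[Si](C)(C)OC[C@@](CCC=C(C)C)(C)C=O | intermediate
5 | (S)-tert-butyl{[2-(dimethoxymethyl)-2,6-dimethylhept-5-en-1-yl]oxy}dimethylsilane | CC(C)(C)[Si](C)(C)OC[C@@](CCC=C(C)C)(C)C(OC)OC | intermediate
6 | (S)-5-(tert-butyldimethylsilyloxy)-4-(dimethoxymethyl)-4-methylpentanal | CC(C)(C)[Si](C)(C)OC[C@@](CCC=O)(C)C(OC)OC | intermediate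
7 | (S)-5-(tert-butyldimethylsilyloxy)-4-(dimethoxymethyl)-4-methylpentanoic acid | CC(C)(C)[Si](C)(C)OC[C@@](CCC(=O)O)(C)C(OC)OC | intermediate
8 | (S)-4-(dimethoxymethyl)-5-hydroxy-4-methylpentanoic acid | OC[C@@](CCC(=O)O)(C)C(OC)OC | intermediate
9 | (S)-5-(dimethoxymethyl)-5-methyltetrahydro-2H-pyran-2-one | COC(OC)[C@]1(C)COC(=O)CC1 | intermediate
10 | (5S)-5-(dimethoxymethyl)-5-methyl-3-(phenylselanyl)tetrahydro-2H-pyran-2-one (C3 epimers) | COC(OC)[C@]1(C)COC(=O)C([Se]c2ccccc2)C1 | intermediate
11 | (S)-5-(dimethoxymethyl)-5-methyl-5,6-dihydro-2H-pyran-2-one | COC(OC)[C@]1(C)COC(=O)C=C1 | intermediate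
12 | (S)-3-methyl-6-oxo-3,6-dihydro-2H-pyran-3-carbaldehyde | O=C[C@]1(C)COC(=O)C=C1 | intermediate
13 | methyl tiglate, methyl (E)-2-methylbut-2-enoate | C/C=C(\C)C(=O)OC | starting material
14 | methyl (E)-5-hydroxy-2-methyl-5-[(S)-3-methyl-6-oxo-3,6-dihydro-2H-pyran-3-yl]pent-2-enoate (carbinol epimers) | COC(=O)/C(C)=C/CC(O)[C@]1(C)COC(=O)C=C1 | intermediate
15 | methyl 8-hydroxy-5,8a-dimethyl-3-oxo-3,4,4a,5,8,8a-hexahydro-1H-isochromene-5-carboxylate; labdane numbering: C1=C2, 3-OH (both epimers), 18-Me α, C19 β in the lactone C19–O–C7(=O)–C6, H-5 α, 20-Me β, C9 ester trans to C6 | C1[C@@]2(C)C(O)C=C[C@@](C(=O)OC)(C)[C@H]2CC(=O)O1 | intermediate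
16 | methyl 5,8a-dimethyl-3,8-dioxo-3,4,4a,5,8,8a-hexahydro-1H-isochromene-5-carboxylate (1-en-3-one; C4, C5, C10 as in 15) | C1[C@@]2(C)C(=O)C=C[C@@](C(=O)OC)(C)[C@H]2CC(=O)O1 | intermediate
17 | methyl 5,8a-dimethyl-3,8-dioxooctahydro-1H-isochromene-5-carboxylate (3-ketone; C4, C5, C10 as in 15) | C1[C@@]2(C)C(=O)CC[C@@](C(=O)OC)(C)[C@H]2CC(=O)O1 | intermediate
18 | methyl 8-hydroxy-5,8a-dimethyl-3-oxooctahydro-1H-isochromene-5-carboxylate (3β-OH; C4, C5, C10 as in 15) | C1[C@@]2(C)[C@@H](O)CC[C@@](C(=O)OC)(C)[C@H]2CC(=O)O1 | intermediate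
19 | methyl 4-hydroxy-3-(hydroxymethyl)-1,3-dimethyl-2-(2-oxobutyl)cyclohexane-1-carboxylate (3β-OH, 19-OH β-axial, H-5 α, 20-Me β) | OC[C@@]1(C)[C@@H](O)CC[C@@](C(=O)OC)(C)[C@H]1CC(=O)CC | intermediate
20 | 3β,19-dihydroxy-11,12,13,14,15,16-hexanorlabdane-7,9-dione (H-5 α, 20-Me β, trans-decalin; C8 unassigned, largely enolised) | OC[C@@]1(C)[C@@H](O)CC[C@@]2(C)[C@H]1CC(=O)C(C)C2=O | intermediate
21 | 7-isobutoxy-3β,19-dihydroxy-11,12,13,14,15,16-hexanorlabd-7-en-9-one | OC[C@@]1(C)[C@@H](O)CC[C@@]2(C)[C@H]1CC(OCC(C)C)=C(C)C2=O | intermediate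
22 | 7-isobutoxy-3β,19-(isopropylidenedioxy)-11,12,13,14,15,16-hexanorlabd-7-en-9-one | CC1(C)OC[C@@]2(C)[C@@H](O1)CC[C@@]3(C)[C@H]2CC(OCC(C)C)=C(C)C3=O | intermediate
23 | (3R,4R)-tetrahydrofuran-3,4-diol (1,4-anhydro-D-threitol) | O[C@H]1[C@H](O)COC1 | starting material
24 | (3R,4R)-4-(triisopropylsilyloxy)tetrahydrofuran-3-ol | O[C@H]1[C@H](O[Si](C(C)C)(C(C)C)C(C)C)COC1 | intermediate
25 | (R)-4-(triisopropylsilyloxy)dihydrofuran-3(2H)-one | O=C1[C@H](O[Si](C(C)C)(C(C)C)C(C)C)COC1 | intermediate
26 | (3S,4R)-3-ethynyl-4-(triisopropylsilyloxy)tetrahydrofuran-3-ol | C#C[C@]1([C@H](O[Si](C(C)C)(C(C)C)C(C)C)COC1)O | intermediate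
27 | 7-isobutoxy-9ξ,13-dihydroxy-3β,19-(isopropylidenedioxy)-14-(triisopropylsilyloxy)-15,16-epoxylabd-7-en-11-yne (13S,14R) | CC1(C)OC[C@@]2(C)[C@@H](O1)CC[C@@]3(C)[C@H]2CC(OCC(C)C)=C(C)C3(O)C#C[C@]4([C@H](O[Si](C(C)C)(C(C)C)C(C)C)COC4)O | intermediate
28 | 7-isobutoxy-9ξ,13-dihydroxy-3β,19-(isopropylidenedioxy)-14-(triisopropylsilyloxy)-15,16-epoxylabd-7-ene (13S,14R) | CC1(C)OC[C@@]2(C)[C@@H](O1)CC[C@@]3(C)[C@H]2CC(OCC(C)C)=C(C)C3(O)CC[C@]4([C@H](O[Si](C(C)C)(C(C)C)C(C)C)COC4)O | intermediate
29 | 3β,13,19-trihydroxy-14-(triisopropylsilyloxy)-15,16-epoxylabd-8-en-7-one (13S,14R) | OC[C@@]1(C)[C@@H](O)CC[C@@]2(C)[C@H]1CC(=O)C(C)=C2CC[C@]3([C@H](O[Si](C(C)C)(C(C)C)C(C)C)COC3)O | intermediate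
30 | 3β,19-dihydroxy-14-(triisopropylsilyloxy)-9α,13:15,16-diepoxylabdan-7-one (8α-Me, 13S,14R) | OC[C@@]1(C)[C@@H](O)CC[C@@]2(C)[C@H]1CC(=O)[C@@H](C)[C@]23CC[C@]4([C@H](O[Si](C(C)C)(C(C)C)C(C)C)COC4)O3 | intermediate
31 | 3β,19-diacetoxy-14-(triisopropylsilyloxy)-9α,13:15,16-diepoxylabdan-7-one | CC(=O)OC[C@@]1(C)[C@@H](OC(C)=O)CC[C@@]2(C)[C@H]1CC(=O)[C@@H](C)[C@]23CC[C@]4([C@H](O[Si](C(C)C)(C(C)C)C(C)C)COC4)O3 | intermediate
32 | 3β,19-diacetoxy-7-(chloroacetoxy)-14-(triisopropylsilyloxy)-9α,13:15,16-diepoxylabd-6-ene | CC(=O)OC[C@@]1(C)[C@@H](OC(C)=O)CC[C@@]2(C)[C@H]1C=C(OC(=O)CCl)[C@@H](C)[C@]23CC[C@]4([C@H](O[Si](C(C)C)(C(C)C)C(C)C)COC4)O3 | intermediate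
33 | 6α,7α-epoxide of 32 (7β-chloroacetoxy) | CC(=O)OC[C@@]1(C)[C@@H](OC(C)=O)CC[C@@]2(C)[C@H]1[C@H]5O[C@@]5(OC(=O)CCl)[C@@H](C)[C@]23CC[C@]4([C@H](O[Si](C(C)C)(C(C)C)C(C)C)COC4)O3 | intermediate
34 | 3β,19-diacetoxy-6β-(chloroacetoxy)-14-(triisopropylsilyloxy)-9α,13:15,16-diepoxylabdan-7-one | CC(=O)OC[C@@]1(C)[C@@H](OC(C)=O)CC[C@@]2(C)[C@H]1[C@H](OC(=O)CCl)C(=O)[C@@H](C)[C@]23CC[C@]4([C@H](O[Si](C(C)C)(C(C)C)C(C)C)COC4)O3 | intermediate
35 | 3β,19-diacetoxy-6β-(chloroacetoxy)-14-hydroxy-9α,13:15,16-diepoxylabdan-7-one (13S,14R) | CC(=O)OC[C@@]1(C)[C@@H](OC(C)=O)CC[C@@]2(C)[C@H]1[C@H](OC(=O)CCl)C(=O)[C@@H](C)[C@]23CC[C@]4([C@H](O)COC4)O3 | intermediate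
36 | 3β,19-diacetoxy-6β-(chloroacetoxy)-9α,13R:15,16-diepoxylabd-14-en-7-one | CC(=O)OC[C@@]1(C)[C@@H](OC(C)=O)CC[C@@]2(C)[C@H]1[C@H](OC(=O)CCl)C(=O)[C@@H](C)[C@]23CC[C@]4(C=COC4)O3 | intermediate
37 | CNP0317137.1, 3β,19-diacetoxy-6β-hydroxy-9α,13R:15,16-diepoxylabd-14-en-7-one | CC(=O)OC[C@@]1(C)[C@@H](OC(C)=O)CC[C@@]2(C)[C@H]1[C@H](O)C(=O)[C@@H](C)[C@]21CC[C@]2(C=COC2)O1 | target

**Step count and risks**

Total step count: 27. Longest linear sequence: 24 steps (steps 1–15 and 19–27; steps 16–18 make the side-chain fragment).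

Steps most likely to fail:

Step 9 (key step). The second γ-deprotonation may be slower than attack of the excess dienolate on the lactone carbonyl, or the aldol stage may stay α-selective, so that the Michael closure never starts. The fallback uses known chemistry, sets out from 12 and 13 and comes back at 16. Ester 13 would be converted into its silyl ketene acetal tert-butyl[(1-methoxy-2-methylbuta-1,3-dien-1-yl)oxy]dimethylsilane F1 (LiN(iPr)2, t-BuMe2SiCl, THF/DMPU, −78 °C). A vinylogous Mukaiyama aldol addition of F1 to 12 (BF3·OEt2, CH2Cl2, −78 °C) should give hydroxy enoate 14, now isolated. Dess–Martin oxidation would give the keto enoate methyl (E)-2-methyl-5-oxo-5-[(S)-3-methyl-6-oxo-3,6-dihydro-2H-pyran-3-yl]pent-2-enoate F2. Its doubly activated C2 methylene is enolised by a mild base (Cs2CO3, MeCN, 0 °C), and the stabilised extended enolate should close ring A through C10 by the same 6-exo-trig Michael addition to give enone 16 directly.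

Step 24. The epoxide may rearrange through the acid-catalysed pathway with retention (6α-ester), or the ether at C9 may be lost by β-elimination at the high temperature. The fallback sets out from 31 and comes back at 34. Ketone 31 would be converted into the silyl enol ether 3β,19-diacetoxy-7-(trimethylsilyloxy)-14-(triisopropylsilyloxy)-9α,13:15,16-diepoxylabd-6-ene F4 (LiN(SiMe3)2, Me3SiCl, THF, −78 °C). Bromination with N-bromosuccinimide from the open α-face should give the bromo ketone 6α-bromo-3β,19-diacetoxy-14-(triisopropylsilyloxy)-9α,13:15,16-diepoxylabdan-7-one F5. SN2 displacement with caesium chloroacetate (DMF, rt) would then invert C6 and give 34.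

Step 19. The basic acetylide may deprotonate the vinylogous ester at C6 instead of adding, or the bulky nucleophile may fail to reach the neopentyl C9 carbonyl. The fallback sets out from 22 (with 25) and comes back at 27. The smallest acetylide (HC≡CMgBr, CeCl3, THF, −78 → 0 °C) would be added to 22 to give the ethynyl carbinol 9ξ-hydroxy-7-isobutoxy-3β,19-(isopropylidenedioxy)-13,14,15,16-tetranorlabd-7-en-11-yne F3. Double deprotonation of F3 (n-BuLi, 2 equiv) and addition of the alkynyl dianion to ketone 25, again anti to the silyloxy group, would form the C12–C13 bond in place of the C9–C11 bond and give 27.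

Further compounds
F1 | step 9 | tert-butyl[(1-methoxy-2-methylbuta-1,3-dien-1-yl)oxy]dimethylsilane | COC(O[Si](C)(C)C(C)(C)C)=C(C)C=C
F2 | step 9 | methyl (E)-2-methyl-5-oxo-5-[(S)-3-methyl-6-oxo-3,6-dihydro-2H-pyran-3-yl]pent-2-enoate | COC(=O)/C(C)=C/CC(=O)[C@]1(C)COC(=O)C=C1
F3 | step 19 | 9ξ-hydroxy-7-isobutoxy-3β,19-(isopropylidenedioxy)-13,14,15,16-tetranorlabd-7-en-11-yne | CC1(C)OC[C@@]2(C)[C@@H](O1)CC[C@@]3(C)[C@H]2CC(OCC(C)C)=C(C)C3(O)C#C
F4 | step 24 | 3β,19-diacetoxy-7-(trimethylsilyloxy)-14-(triisopropylsilyloxy)-9α,13:15,16-diepoxylabd-6-ene | CC(=O)OC[C@@]1(C)[C@@H](OC(C)=O)CC[C@@]2(C)[C@H]1C=C(O[Si](C)(C)C)[C@@H](C)[C@]23CC[C@]4([C@H](O[Si](C(C)C)(C(C)C)C(C)C)COC4)O3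
F5 | step 24 | 6α-bromo-3β,19-diacetoxy-14-(triisopropylsilyloxy)-9α,13:15,16-diepoxylabdan-7-one | CC(=O)OC[C@@]1(C)[C@@H](OC(C)=O)CC[C@@]2(C)[C@H]1[C@@H](Br)C(=O)[C@@H](C)[C@]23CC[C@]4([C@H](O[Si](C(C)C)(C(C)C)C(C)C)COC4)O3
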